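## Retrosynthetic overview

- The target is a 5,6,7-trimethoxyflavone carrying a 3-hydroxy-2,4,5-trimethoxyphenyl ring B; it has no stereocentre. The last operations are O-debenzylation at C3′, O-methylation at C5, C6 and C7, and removal of two tert-butyl groups.
- The strategy rests on ring A: C5, C6 and C7 carry three adjacent oxygens and C8 carries hydrogen para to C5, fused to ring C through C4a–C8a. This is the phenol / two alkyne carbons / ketene CH pattern of a vinylketene–alkyne benzannulation.
- Key disconnection: ring A (C5–C6, C7–C8, C4a–C5) from a 2-aryl-6-(diazoacetyl)-4-pyranone and di-tert-butoxyethyne.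
- The diazoketone comes from the pyranone-2-carboxylic acid, made from the ring B aroylacetone and diethyl oxalate (ring C). The ring B ketone comes from 2′,3′-dihydroxy-4′-methoxyacetophenone by benzylation, bromination, methoxylation and methylation.
- Ring order: ring B is purchased, ring C is closed in step 6, ring A is closed last in step 9.

Key step: step 9

Assumption: 2′,3′-dihydroxy-4′-methoxyacetophenone and di-tert-butoxyethyne are taken as purchasable, and the ynol ether is kept below 40 °C while in excess because it loses isobutene on heating.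

## Route

Step 1
Reactants: 1 1-(2,3-dihydroxy-4-methoxyphenyl)ethan-1-one
Product: 2 1-[3-(benzyloxy)-2-hydroxy-4-methoxyphenyl]ethan-1-one
Conditions: BnBr (1.05 equiv), K2CO3 (1.1 equiv), acetone, reflux
Reagents that add atoms: benzyl bromide BrCc1ccccc1
Why: Williamson etherification under weak base should alkylate only the C3 hydroxyl, because the C2 hydroxyl is held in a hydrogen bond to the acetyl carbonyl and is both less acidic and less nucleophilic.

Step 2
Reactants: 2 1-[3-(benzyloxy)-2-hydroxy-4-methoxyphenyl]ethan-1-one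
Product: 3 1-[3-(benzyloxy)-5-bromo-2-hydroxy-4-methoxyphenyl]ethan-1-one
Conditions: NBS (1.05 equiv), MeCN, 0 °C → rt
Reagents that add atoms: N-bromosuccinimide O=C1CCC(=O)N1Br
Why: Electrophilic aromatic bromination should go to C5, the only open position para to the free phenol and ortho to the C4 methoxy group, whereas C6 is deactivated by the neighbouring acetyl group.

Step 3
Reactants: 3 1-[3-(benzyloxy)-5-bromo-2-hydroxy-4-methoxyphenyl]ethan-1-one
Product: 4 1-[3-(benzyloxy)-2-hydroxy-4,5-dimethoxyphenyl]ethan-1-one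
Conditions: NaOMe (5 equiv, in MeOH), CuBr (10 mol %), DMF, 110 °C; aq. HCl work-up
Reagents that add atoms: sodium methoxide [Na+].[O-]C
Why: Copper-catalysed Ullmann-type methoxylation of bromophenols with NaOMe is an established aryl C–O coupling, and the substrate reacts as its phenoxide, which keeps the acetyl group from enolising or condensing.

Step 4
Reactants: 4 1-[3-(benzyloxy)-2-hydroxy-4,5-dimethoxyphenyl]ethan-1-one
Product: 5 1-[3-(benzyloxy)-2,4,5-trimethoxyphenyl]ethan-1-one
Conditions: MeI (3 equiv), K2CO3 (2 equiv), DMF, 50 °C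
Reagents that add atoms: iodomethane CI
Why: Williamson O-methylation of the chelated phenol with MeI and K2CO3 in DMF is routine for 2-hydroxyacetophenones and leaves the benzyl ether untouched.

Step 5
Reactants: 5 1-[3-(benzyloxy)-2,4,5-trimethoxyphenyl]ethan-1-one; 6 ethyl acetate
Product: 7 1-[3-(benzyloxy)-2,4,5-trimethoxyphenyl]butane-1,3-dione
Conditions: NaH (2.5 equiv), EtOAc (5 equiv), THF, reflux; aq. HCl work-up
Reagents that add atoms: none
Why: Crossed Claisen condensation of the ketone enolate with ethyl acetate is driven forward by irreversible deprotonation of the β-diketone that forms.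

Step 6
Reactants: 7 1-[3-(benzyloxy)-2,4,5-trimethoxyphenyl]butane-1,3-dione; 8 diethyl oxalate
Product: 10 ethyl 6-[3-(benzyloxy)-2,4,5-trimethoxyphenyl]-4-oxo-4H-pyran-2-carboxylate, via triketo ester 9 (not isolated)
Conditions: NaOEt (3 equiv), (CO2Et)2 (1.5 equiv), EtOH, rt → reflux; then conc. HCl (to pH 1), EtOH, reflux
Reagents that add atoms: none
Why: Claisen acylation of the β-diketone at its terminal methyl group by diethyl oxalate (the reactivity used to make chelidonic acid from acetone) gives the 2,4,6-triketo ester, and acid-catalysed cyclodehydration between its two outer carbonyl groups closes the 4-pyranone ring C.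

Step 7
Reactants: 10 ethyl 6-[3-(benzyloxy)-2,4,5-trimethoxyphenyl]-4-oxo-4H-pyran-2-carboxylate
Product: 11 6-[3-(benzyloxy)-2,4,5-trimethoxyphenyl]-4-oxo-4H-pyran-2-carboxylic acid
Conditions: LiOH·H2O (1.1 equiv), THF/H2O, 0 °C; then 1 M HCl
Reagents that add atoms: lithium hydroxide [Li+].[OH-]
Why: Saponification of the activated 2-carboxylate with one equivalent of LiOH at 0 °C should outrun hydroxide attack on the pyranone ring, and the acidification recloses any ring-opened material.

Step 8
Reactants: 11 6-[3-(benzyloxy)-2,4,5-trimethoxyphenyl]-4-oxo-4H-pyran-2-carboxylic acid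
Product: 13 2-[3-(benzyloxy)-2,4,5-trimethoxyphenyl]-6-(2-diazoacetyl)-4H-pyran-4-one, via acid chloride 12 (not isolated)
Conditions: (COCl)2 (1.3 equiv), DMF (cat.), CH2Cl2, 0 °C → rt, evaporate; CH2N2 (3 equiv), Et2O/THF, 0 °C
Reagents that add atoms: oxalyl chloride O=C(Cl)C(Cl)=O (chlorine of 12); diazomethane C=[N+]=[N-]
Why: Acyl chloride formation followed by acylation of diazomethane (the first stage of the Arndt–Eistert sequence) is the standard route to diazomethyl ketones, and the second equivalent of diazomethane removes the HCl that would otherwise give the chloromethyl ketone.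

Step 9
Reactants: 13 2-[3-(benzyloxy)-2,4,5-trimethoxyphenyl]-6-(2-diazoacetyl)-4H-pyran-4-one; 14 di-tert-butoxyethyne
Product: 18 2-[3-(benzyloxy)-2,4,5-trimethoxyphenyl]-6,7-di-tert-butoxy-5-hydroxy-4H-chromen-4-one, via pyranonylketene 15 (not isolated), via cyclobutenone 16 (not isolated), via dienylketene 17 (not isolated)
Conditions: 14 (3 equiv), hν (405 nm LED), ClCH2CH2Cl (degassed), 20 °C; excess 14 removed in vacuo; PhMe, 80 °C
Reagents that add atoms: none
Why: Excitation of the diazo n→π* band expels N2 and the pyranonyl group migrates to the carbene carbon (Wolff rearrangement, making C8–C8a) to give ketene 15, whose C=C adds across the electron-rich alkyne 14 in a (2+2) cycloaddition (C5–C6 and C7–C8) to cyclobutenone 16. On warming, 16 opens by reversible 4π electrocyclic cleavage to dienylketene 17, and the isomer with the pyranonyl group cis to the ketene is drained by a thermal disrotatory 6π electrocyclisation that joins the ketene carbon to the pyranone carbon α to the ring carbonyl (C4a–C5) and so closes ring A. Tautomerisation of the resulting cyclohexadienone gives the C5 phenol, hydrogen-bonded to the C4 carbonyl. The closest known reaction is the diazoketone form of the Danheiser benzannulation of aryl, heteroaryl and alkenyl diazomethyl ketones with alkoxyalkynes, together with the known ketene (2+2) cycloadditions of 14. No stereocentre is formed in 18, since the sp3 carbon of racemic 16 is lost on ring opening. The symmetric alkyne removes the regiochemical question and only C4a is conjugated to the dienylketene through the C8a=C4a bond, while chemoselectivity rests on 405 nm light, which the diazoketone should absorb and the pyranone should not, and on excess 14, which should trap 15 faster than it dimerises.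

Step 10
Reactants: 18 2-[3-(benzyloxy)-2,4,5-trimethoxyphenyl]-6,7-di-tert-butoxy-5-hydroxy-4H-chromen-4-one
Product: 19 2-[3-(benzyloxy)-2,4,5-trimethoxyphenyl]-5,6,7-trihydroxy-4H-chromen-4-one
Conditions: TFA/CH2Cl2 (1:4), H2O (5 equiv), 0 °C → rt, under argon
Reagents that add atoms: none
Why: Acidolysis of aryl tert-butyl ethers by TFA runs through the tert-butyl cation (SN1/E1), which water should intercept before it can alkylate C8, while the benzyl and methyl ethers are stable under these mild conditions.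

Step 11
Reactants: 19 2-[3-(benzyloxy)-2,4,5-trimethoxyphenyl]-5,6,7-trihydroxy-4H-chromen-4-one
Product: 20 2-[3-(benzyloxy)-2,4,5-trimethoxyphenyl]-5,6,7-trimethoxy-4H-chromen-4-one
Conditions: Me2SO4 (6 equiv), K2CO3 (8 equiv), acetone, reflux, under argon
Reagents that add atoms: dimethyl sulfate COS(=O)(=O)OC
Why: Williamson permethylation with dimethyl sulfate and K2CO3 in refluxing acetone is the standard way to methylate all ring A hydroxyls of a flavone, the hydrogen-bonded C5 hydroxyl included, and with this weak base O-alkylation should dominate over alkylation at C8.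

Step 12
Reactants: 20 2-[3-(benzyloxy)-2,4,5-trimethoxyphenyl]-5,6,7-trimethoxy-4H-chromen-4-one
Product: 21 agecorynin G, 2-(3-hydroxy-2,4,5-trimethoxyphenyl)-5,6,7-trimethoxy-4H-chromen-4-one
Conditions: H2 (1 atm), Pd/C (10%), EtOAc/MeOH, rt
Reagents that add atoms: none
Why: Catalytic hydrogenolysis of the benzyl aryl ether over Pd/C frees the C3′ hydroxyl without touching the methyl ethers or the flavone C2=C3 bond, which is inert to hydrogen at atmospheric pressure.

## Compound list

1 | 1-(2,3-dihydroxy-4-methoxyphenyl)ethan-1-one | CC(=O)c1ccc(OC)c(O)c1O | starting material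
2 | 1-[3-(benzyloxy)-2-hydroxy-4-methoxyphenyl]ethan-1-one | CC(=O)c1ccc(OC)c(OCc2ccccc2)c1O | intermediate
3 | 1-[3-(benzyloxy)-5-bromo-2-hydroxy-4-methoxyphenyl]ethan-1-one | CC(=O)c1cc(Br)c(OC)c(OCc2ccccc2)c1O | intermediate
4 | 1-[3-(benzyloxy)-2-hydroxy-4,5-dimethoxyphenyl]ethan-1-one | CC(=O)c1cc(OC)c(OC)c(OCc2ccccc2)c1O | intermediate
5 | 1-[3-(benzyloxy)-2,4,5-trimethoxyphenyl]ethan-1-one | CC(=O)c1cc(OC)c(OC)c(OCc2ccccc2)c1OC | intermediate
6 | ethyl acetate | CCOC(C)=O | starting material
7 | 1-[3-(benzyloxy)-2,4,5-trimethoxyphenyl]butane-1,3-dione | CC(=O)CC(=O)c1cc(OC)c(OC)c(OCc2ccccc2)c1OC | intermediate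
8 | diethyl oxalate | CCOC(=O)C(=O)OCC | starting material
9 | ethyl 6-[3-(benzyloxy)-2,4,5-trimethoxyphenyl]-2,4,6-trioxohexanoate | CCOC(=O)C(=O)CC(=O)CC(=O)c1cc(OC)c(OC)c(OCc2ccccc2)c1OC | intermediate
10 | ethyl 6-[3-(benzyloxy)-2,4,5-trimethoxyphenyl]-4-oxo-4H-pyran-2-carboxylate | CCOC(=O)c1cc(=O)cc(-c2cc(OC)c(OC)c(OCc3ccccc3)c2OC)o1 | intermediate
11 | 6-[3-(benzyloxy)-2,4,5-trimethoxyphenyl]-4-oxo-4H-pyran-2-carboxylic acid | OC(=O)c1cc(=O)cc(-c2cc(OC)c(OC)c(OCc3ccccc3)c2OC)o1 | intermediate
12 | 6-[3-(benzyloxy)-2,4,5-trimethoxyphenyl]-4-oxo-4H-pyran-2-carbonyl chloride | ClC(=O)c1cc(=O)cc(-c2cc(OC)c(OC)c(OCc3ccccc3)c2OC)o1 | intermediate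
13 | 2-[3-(benzyloxy)-2,4,5-trimethoxyphenyl]-6-(2-diazoacetyl)-4H-pyran-4-one | [N-]=[N+]=CC(=O)c1cc(=O)cc(-c2cc(OC)c(OC)c(OCc3ccccc3)c2OC)o1 | intermediate
14 | di-tert-butoxyethyne | CC(C)(C)OC#COC(C)(C)C | starting material
15 | 2-[3-(benzyloxy)-2,4,5-trimethoxyphenyl]-6-(2-oxoethenyl)-4H-pyran-4-one | O=C=Cc1cc(=O)cc(-c2cc(OC)c(OC)c(OCc3ccccc3)c2OC)o1 | intermediate
16 | 2-[3-(benzyloxy)-2,4,5-trimethoxyphenyl]-6-(2,3-di-tert-butoxy-4-oxocyclobut-2-en-1-yl)-4H-pyran-4-one (racemic) | O=C1C(OC(C)(C)C)=C(OC(C)(C)C)C1c2cc(=O)cc(-c3cc(OC)c(OC)c(OCc4ccccc4)c3OC)o2 | intermediate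
17 | (3E)-4-{6-[3-(benzyloxy)-2,4,5-trimethoxyphenyl]-4-oxo-4H-pyran-2-yl}-2,3-di-tert-butoxybuta-1,3-dien-1-one | O=C=C(OC(C)(C)C)/C(OC(C)(C)C)=C\c1cc(=O)cc(-c2cc(OC)c(OC)c(OCc3ccccc3)c2OC)o1 | intermediate
18 | 2-[3-(benzyloxy)-2,4,5-trimethoxyphenyl]-6,7-di-tert-butoxy-5-hydroxy-4H-chromen-4-one | CC(C)(C)Oc1cc2oc(-c3cc(OC)c(OC)c(OCc4ccccc4)c3OC)cc(=O)c2c(O)c1OC(C)(C)C | intermediate
19 | 2-[3-(benzyloxy)-2,4,5-trimethoxyphenyl]-5,6,7-trihydroxy-4H-chromen-4-one | Oc1cc2oc(-c3cc(OC)c(OC)c(OCc4ccccc4)c3OC)cc(=O)c2c(O)c1O | intermediate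
20 | 2-[3-(benzyloxy)-2,4,5-trimethoxyphenyl]-5,6,7-trimethoxy-4H-chromen-4-one | COc1cc2oc(-c3cc(OC)c(OC)c(OCc4ccccc4)c3OC)cc(=O)c2c(OC)c1OC | intermediate
21 | agecorynin G, 2-(3-hydroxy-2,4,5-trimethoxyphenyl)-5,6,7-trimethoxy-4H-chromen-4-one | COc1cc(-c2cc(=O)c3c(OC)c(OC)c(OC)cc3o2)c(OC)c(O)c1OC | target

Total step count: 12
Longest linear sequence: 12 steps (1 → 21)

## Steps most likely to fail

**1. Step 9 (photochemical benzannulation).** The pyranone diazoketone and a 1,2-dialkoxyalkyne have not been paired before. What may go wrong: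
- light absorbed by the aryl pyranone, leading to photodimerisation or ring rearrangement;
- oligomerisation of the ketene before it meets the alkyne;
- capture of the dienylketene by a second alkyne;
- a slow 6π closure onto the electron-poor enone carbon;
- thermal loss of isobutene from the ynol ether or from the cyclobutenone. Partial loss of tert-butyl groups from 18 itself would be harmless, since step 10 removes them.

Fallback: ring A would be bought and ring C closed last by Baker–Venkataraman chemistry, setting out from 5 and coming back at 20.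
- The haloform reaction (NaOCl, aq. NaOH, dioxane) should degrade ketone 5 to 3-(benzyloxy)-2,4,5-trimethoxybenzoic acid F1.
- Oxalyl chloride with catalytic DMF should give 3-(benzyloxy)-2,4,5-trimethoxybenzoyl chloride F2.
- Acylation of purchased 1-(6-hydroxy-2,3,4-trimethoxyphenyl)ethan-1-one (CC(=O)c1c(O)cc(OC)c(OC)c1OC) in pyridine should give 2-acetyl-3,4,5-trimethoxyphenyl 3-(benzyloxy)-2,4,5-trimethoxybenzoate F3.
- KOH in pyridine at 50 °C should move the aroyl group to carbon and give 1-[3-(benzyloxy)-2,4,5-trimethoxyphenyl]-3-(6-hydroxy-2,3,4-trimethoxyphenyl)propane-1,3-dione F4.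
- Cyclodehydration (catalytic H2SO4, AcOH, 90 °C) should close ring C and give 20, which re-enters the route at step 12.

**2. Step 8 (diazoketone formation).** What may go wrong: dipolar cycloaddition of diazomethane to the doubly acyl-activated C=C bond of the pyranone, chloride capture to the chloromethyl ketone, or attack of oxalyl chloride on the pyranone carbonyl oxygen.

Fallback: the diazo group would be introduced by diazo transfer instead of acylation of diazomethane, setting out from 7 and coming back at 13.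
- Diketone 7 would be acylated at its terminal methyl group with methyl 2,2-dimethoxypropanoate (NaH, THF, reflux) to give 1-[3-(benzyloxy)-2,4,5-trimethoxyphenyl]-6,6-dimethoxyheptane-1,3,5-trione F5.
- Acid (HCl in MeOH, then aq. HCl) should cyclise it and unmask the ketone to give 2-acetyl-6-[3-(benzyloxy)-2,4,5-trimethoxyphenyl]-4H-pyran-4-one F6.
- Enolisation with LiN(SiMe3)2 at −78 °C and trifluoroacetylation with 2,2,2-trifluoroethyl trifluoroacetate should give 1-{6-[3-(benzyloxy)-2,4,5-trimethoxyphenyl]-4-oxo-4H-pyran-2-yl}-4,4,4-trifluorobutane-1,3-dione F7.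
- Detrifluoroacetylative diazo transfer with methanesulfonyl azide (Et3N, H2O, MeCN) should give 13.

**3. Step 3 (copper-catalysed methoxylation).** What may go wrong: slow oxidative addition into the very electron-rich bromophenoxide, with reductive loss of bromine or base-induced condensation of the acetyl group taking over.

Fallback: the C5 oxygen would be introduced by Elbs persulfate oxidation instead of by halogenation and coupling, setting out from 2 and coming back at 5.
- K2S2O8 in aq. NaOH/pyridine should sulfate phenol 2 para to the hydroxyl and give potassium 5-acetyl-3-(benzyloxy)-4-hydroxy-2-methoxyphenyl sulfate F8.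
- Warm aq. HCl should hydrolyse it to 1-[3-(benzyloxy)-2,5-dihydroxy-4-methoxyphenyl]ethan-1-one F9.
- Double O-methylation (MeI, K2CO3, DMF) should give 5.

Further compounds
F1 | step 9 | 3-(benzyloxy)-2,4,5-trimethoxybenzoic acid | OC(=O)c1cc(OC)c(OC)c(OCc2ccccc2)c1OC
F2 | step 9 | 3-(benzyloxy)-2,4,5-trimethoxybenzoyl chloride | ClC(=O)c1cc(OC)c(OC)c(OCc2ccccc2)c1OC
F3 | step 9 | 2-acetyl-3,4,5-trimethoxyphenyl 3-(benzyloxy)-2,4,5-trimethoxybenzoate | CC(=O)c1c(OC(=O)c2cc(OC)c(OC)c(OCc3ccccc3)c2OC)cc(OC)c(OC)c1OC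
F4 | step 9 | 1-[3-(benzyloxy)-2,4,5-trimethoxyphenyl]-3-(6-hydroxy-2,3,4-trimethoxyphenyl)propane-1,3-dione | O=C(CC(=O)c1c(O)cc(OC)c(OC)c1OC)c1cc(OC)c(OC)c(OCc2ccccc2)c1OC
F5 | step 8 | 1-[3-(benzyloxy)-2,4,5-trimethoxyphenyl]-6,6-dimethoxyheptane-1,3,5-trione | COC(C)(OC)C(=O)CC(=O)CC(=O)c1cc(OC)c(OC)c(OCc2ccccc2)c1OC
F6 | step 8 | 2-acetyl-6-[3-(benzyloxy)-2,4,5-trimethoxyphenyl]-4H-pyran-4-one | CC(=O)c1cc(=O)cc(-c2cc(OC)c(OC)c(OCc3ccccc3)c2OC)o1
F7 | step 8 | 1-{6-[3-(benzyloxy)-2,4,5-trimethoxyphenyl]-4-oxo-4H-pyran-2-yl}-4,4,4-trifluorobutane-1,3-dione | O=C(CC(=O)C(F)(F)F)c1cc(=O)cc(-c2cc(OC)c(OC)c(OCc3ccccc3)c2OC)o1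
F8 | step 3 | potassium 5-acetyl-3-(benzyloxy)-4-hydroxy-2-methoxyphenyl sulfate | CC(=O)c1cc(OS(=O)(=O)[O-])c(OC)c(OCc2ccccc2)c1O.[K+]
F9 | step 3 | 1-[3-(benzyloxy)-2,5-dihydroxy-4-methoxyphenyl]ethan-1-one | CC(=O)c1cc(O)c(OC)c(OCc2ccccc2)c1O
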